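The route rests on cutting the C4–C4a aryl bond and the C11–C18 methyl bond, so that the vicinal C4/C11 stereodiad beside ring A becomes a trans-3-methyl-4-arylbutanolide in which acetal carbon C3 and carbonyl carbon C12 are the two differentiated arms. In one flask an aryl cuprate adds to the crystalline (5R)-menthyloxybutenolide 4 and the enolate is methylated, so one purchased centre fixes 4S and 11S. The precursor is 4 plus a 3-silyloxy-4-methoxyphenyl Grignard reagent. Afterwards C12 is extended by Julia olefination, the C3 dithiane anion takes C2–C1, ring B closes at C8a by phenoxide-directed hydroxyalkylation, C20 enters via an o-quinone methide and C6 is carboxylated last.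

Key step: step 5

Numbering and abbreviations: tetralin C1 (CH–CH3, methyl C20), C2, C3, C4 (CH bearing the chain), C4a, C5 (aromatic CH), C6 (CO2Me), C7 (OMe), C8 (OH), C8a; chain C11 (CH–CH3, methyl C18), C12–C14, C15 (CH–CH3), C16 (CH2OH). Ar = 4-methoxy-3-[(triisopropylsilyl)oxy]phenyl; TBS = tert-butyldimethylsilyl; PT = 1-phenyl-1H-tetrazol-5-yl.

Remark on the chemistry: the C8 oxygen is carried as a TIPS ether, which is stable to BF3/dithiol, alkyllithiums and Raney Ni and is removed by fluoride beside an aldehyde. (R)-3-Bromo-2-methylpropan-1-ol 17 is assumed to be purchased as the single enantiomer.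

Step 1
Reactants: 1 furfural
Product: 2 5-hydroxyfuran-2(5H)-one (racemic hemiacetal)
Conditions: O2, hν (visible), rose bengal (cat.), MeOH, rt
Reagents that add atoms: dioxygen, O=O
Why: Dye-sensitised singlet-oxygen photooxygenation of the furan (Schenck-type [4+2] addition, then methanolysis with loss of the formyl carbon as methyl formate) is the standard entry to this pseudo-acid.

Step 2
Reactants: 2 5-hydroxyfuran-2(5H)-one; 3 (1R,2S,5R)-menthol
Product: 4 (5R)-5-[(1R,2S,5R)-menthyloxy]furan-2(5H)-one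
Conditions: p-TsOH (cat.), toluene, reflux (Dean–Stark); crystallise from hexane, −20 °C; mother liquor re-equilibrated with acid
Reagents that add atoms: none
Why: Acid-catalysed acetalisation gives both acetal epimers, which interconvert under acid while the 5R epimer crystallises (crystallisation-driven resolution), so the acetal centre is set by the menthol auxiliary.

Step 3
Reactants: 5 5-bromo-2-methoxyphenol
Product: 6 (5-bromo-2-methoxyphenoxy)triisopropylsilane
Conditions: TIPSCl, imidazole, DMF, rt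
Reagents that add atoms: chlorotriisopropylsilane, CC(C)[Si](Cl)(C(C)C)C(C)C
Why: Imidazole-promoted O-silylation of a phenol is routine.

Step 4
Reactants: 6 (5-bromo-2-methoxyphenoxy)triisopropylsilane
Product: 7 {4-methoxy-3-[(triisopropylsilyl)oxy]phenyl}magnesium bromide (THF solution, titrated, used directly)
Conditions: Mg turnings (i-Bu2AlH-activated), THF, 40 °C
Reagents that add atoms: magnesium, [Mg]
Why: Oxidative insertion of magnesium into the aryl C–Br bond (Grignard formation) tolerates aryl silyl and methyl ethers.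

Step 5
Reactants: 4 (5R)-5-[(1R,2S,5R)-menthyloxy]furan-2(5H)-one; 7 {4-methoxy-3-[(triisopropylsilyl)oxy]phenyl}magnesium bromide; 8 iodomethane
Product: 11 (3R,4S,5R)-4-Ar-3-methyl-5-[(1R,2S,5R)-menthyloxy]dihydrofuran-2(3H)-one, via bromomagnesium diarylcuprate 9 (not isolated), via bromomagnesium lactone enolate 10 (not isolated)
Conditions: 7 (2.2 equiv), CuBr·SMe2 (1.1 equiv), THF–Me2S, −78 °C; then 4, −78 → −40 °C; then 8 (5 equiv), DMPU, −40 → 0 °C; NH4Cl work-up
Reagents that add atoms: iodomethane (8), CI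
Why: Transmetalation of 7 to copper gives cuprate 9, which adds 1,4 to the butenolide through a copper–alkene π-complex and a β-cuprio enolate that reductively eliminates the C4–C4a bond, leaving enolate 10 that is C-methylated by 8 in the same flask to form C11–C18. The closest known reaction type is tandem cuprate conjugate addition–enolate alkylation, the standard vicinal difunctionalisation of 5-alkoxybutenolides. No ring is closed. The new C4 centre is controlled by the acetal carbon C3 (lactone C5), whose menthyloxy group shields one face of the flat ring so the aryl group enters anti to it. The new C11 centre is controlled by the aryl group just placed at C4, the planar enolate taking the methyl group on the opposite face, which gives the trans,trans lactone and hence 4S,11S. The step needs 1,4- over 1,2-addition, secured by the soft copper reagent, and two 1,2-anti facial selectivities, secured by the rigid five-membered ring.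

Step 6
Reactants: 11 (3R,4S,5R)-4-Ar-3-methyl-5-[(1R,2S,5R)-menthyloxy]dihydrofuran-2(3H)-one
Product: 12 (2R,3S)-3-(1,3-dithian-2-yl)-3-Ar-2-methylpropanoic acid
Conditions: HS(CH2)3SH (1.2 equiv), BF3·OEt2, CH2Cl2, 0 °C
Reagents that add atoms: propane-1,3-dithiol, SCCCS
Why: Lewis-acid thioacetalisation exchanges both acetal oxygens at C3 for sulfur, freeing the C12 acid and the auxiliary without passing through an enolisable free aldehyde, so C4 and C11 are untouched.

Step 7
Reactants: 12 (2R,3S)-3-(1,3-dithian-2-yl)-3-Ar-2-methylpropanoic acid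
Product: 13 (2R,3S)-3-(1,3-dithian-2-yl)-3-Ar-2-methylpropan-1-ol
Conditions: BH3·THF, THF, 0 °C → rt; MeOH quench
Reagents that add atoms: none
Why: Borane reduction of a carboxylic acid to the primary alcohol is chemoselective and leaves the dithiane and silyl ether alone.

Step 8
Reactants: 13 (2R,3S)-3-(1,3-dithian-2-yl)-3-Ar-2-methylpropan-1-ol
Product: 14 (2R,3S)-3-(1,3-dithian-2-yl)-3-Ar-2-methylpropanal
Conditions: Dess–Martin periodinane, pyridine, CH2Cl2, 0 °C → rt
Reagents that add atoms: none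
Why: Buffered Dess–Martin oxidation of a primary alcohol is non-epimerising at the α-centre C11 and does not oxidise thioacetal sulfur.

Step 9
Reactants: 14 (2R,3S)-3-(1,3-dithian-2-yl)-3-Ar-2-methylpropanal
Product: 15 2-[(1S,2S)-4-methoxy-1-Ar-2-methylbut-3-en-1-yl]-1,3-dithiane (E/Z mixture)
Conditions: Ph3P(CH2OMe)Cl, NaN(SiMe3)2, THF, −78 → 0 °C
Reagents that add atoms: (methoxymethyl)triphenylphosphonium chloride, COC[P+](c1ccccc1)(c1ccccc1)c1ccccc1.[Cl-]
Why: Wittig methoxymethylenation adds C13 as an enol ether; at low temperature the ylide adds to the aldehyde faster than it enolises C11.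

Step 10
Reactants: 15 2-[(1S,2S)-4-methoxy-1-Ar-2-methylbut-3-en-1-yl]-1,3-dithiane
Product: 16 (3S,4S)-4-(1,3-dithian-2-yl)-4-Ar-3-methylbutanal
Conditions: HCl (2 M aq.), THF, 40 °C
Reagents that add atoms: water, O
Why: Acid hydrolysis of the enol ether gives the homologous C13 aldehyde under conditions to which the dithiane and aryl TIPS ether are stable.

Step 11
Reactants: 17 (R)-3-bromo-2-methylpropan-1-ol
Product: 18 (R)-2-methyl-3-(PT-sulfanyl)propan-1-ol
Conditions: PT-SH, K2CO3, acetone, rt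
Reagents that add atoms: 1-phenyl-1H-tetrazole-5-thiol, Sc1nnnn1-c1ccccc1
Why: SN2 S-alkylation of the thiolate by the primary bromide does not touch the stereocentre that becomes C15.

Step 12
Reactants: 18 (R)-2-methyl-3-(PT-sulfanyl)propan-1-ol
Product: 19 5-{[(R)-3-(TBS-oxy)-2-methylpropyl]sulfanyl}-1-phenyl-1H-tetrazole
Conditions: TBSCl, imidazole, DMF, rt
Reagents that add atoms: tert-butyldimethylsilyl chloride, CC(C)(C)[Si](C)(C)Cl
Why: Imidazole-promoted silylation of a primary alcohol is routine.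

Step 13
Reactants: 19 5-{[(R)-3-(TBS-oxy)-2-methylpropyl]sulfanyl}-1-phenyl-1H-tetrazole
Product: 20 5-{[(R)-3-(TBS-oxy)-2-methylpropyl]sulfonyl}-1-phenyl-1H-tetrazole
Conditions: H2O2 (30% aq.), (NH4)6Mo7O24·4H2O (cat.), EtOH, 0 °C → rt
Reagents that add atoms: hydrogen peroxide, OO
Why: Molybdate-catalysed peroxide oxidation of sulfide to sulfone is the usual preparation of Julia–Kocienski reagents.

Step 14
Reactants: 20 5-{[(R)-3-(TBS-oxy)-2-methylpropyl]sulfonyl}-1-phenyl-1H-tetrazole; 16 (3S,4S)-4-(1,3-dithian-2-yl)-4-Ar-3-methylbutanal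
Product: 22 (2S,3E,6S,7S)-7-(1,3-dithian-2-yl)-7-Ar-2,6-dimethylhept-3-en-1-yl TBS ether, via potassium sulfonyl carbanion 21 (not isolated)
Conditions: 20, KN(SiMe3)2, DME, −60 °C; then 16, −60 °C → rt
Reagents that add atoms: none
Why: Julia–Kocienski olefination (carbanion addition, Smiles rearrangement, loss of SO2 and tetrazolone) joins C13 to C14; the alkene geometry is irrelevant because the bond is saturated later, and the aldehyde has no α-stereocentre.

Step 15
Reactants: 22 (2S,3E,6S,7S)-7-(1,3-dithian-2-yl)-7-Ar-2,6-dimethylhept-3-en-1-yl TBS ether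
Product: 24 2-{2-[(1S,2S,4E,6S)-7-(TBS-oxy)-1-Ar-2,6-dimethylhept-4-en-1-yl]-1,3-dithian-2-yl}ethan-1-ol, via 2-lithio-1,3-dithiane 23 (not isolated)
Conditions: t-BuLi, THF–HMPA, −78 °C; then oxirane, −78 → 0 °C
Reagents that add atoms: oxirane, C1CO1
Why: Corey–Seebach umpolung: the lithiated dithiane opens oxirane by SN2 attack, adding C2 and C1 while C3 never becomes a free aldehyde, so benzylic C4 cannot epimerise.

Step 16
Reactants: 24 2-{2-[(1S,2S,4E,6S)-7-(TBS-oxy)-1-Ar-2,6-dimethylhept-4-en-1-yl]-1,3-dithian-2-yl}ethan-1-ol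
Product: 25 (4S,5S,9S)-10-(TBS-oxy)-4-Ar-5,9-dimethyldecan-1-ol
Conditions: Raney Ni (W-2, excess), H2 (1 atm), EtOH, 60 °C
Reagents that add atoms: none
Why: Raney Ni hydrogenolysis of both C–S bonds (Mozingo-type desulfurisation) makes C3 a CH2 group, and the hydrogen-rich catalyst saturates the C13=C14 alkene in the same operation, while silyl ethers and the alcohol are inert.

Step 17
Reactants: 25 (4S,5S,9S)-10-(TBS-oxy)-4-Ar-5,9-dimethyldecan-1-ol
Product: 26 (4S,5S,9S)-10-(TBS-oxy)-4-Ar-5,9-dimethyldecanal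
Conditions: Dess–Martin periodinane, pyridine, CH2Cl2, 0 °C → rt
Reagents that add atoms: none
Why: Dess–Martin oxidation of the only free hydroxyl gives the C1 aldehyde while the phenol is still silylated, so no electron-rich phenol meets the oxidant.

Step 18
Reactants: 26 (4S,5S,9S)-10-(TBS-oxy)-4-Ar-5,9-dimethyldecanal
Product: 27 (4S,5S,9S)-10-(TBS-oxy)-4-(3-hydroxy-4-methoxyphenyl)-5,9-dimethyldecanal
Conditions: Bu4NF (1.1 equiv), AcOH (1.1 equiv), THF, 0 °C
Reagents that add atoms: none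
Why: Fluoride desilylation is selective for the aryl silyl ether because phenoxide is the better leaving group, and acetic acid buffering protects the aldehyde and the primary TBS ether.

Step 19
Reactants: 27 (4S,5S,9S)-10-(TBS-oxy)-4-(3-hydroxy-4-methoxyphenyl)-5,9-dimethyldecanal
Product: 29 (5S)-5-[(2S,6S)-7-(TBS-oxy)-6-methylheptan-2-yl]-2-methoxy-5,6,7,8-tetrahydronaphthalene-1,8-diol (epimers at the carbinol carbon C1 of the target numbering), via chloromagnesium phenoxide 28 (not isolated)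
Conditions: MgCl2, Et3N, MeCN, 50 °C (0.01 M)
Reagents that add atoms: none
Why: Magnesium-phenoxide-directed ortho-hydroxyalkylation (Casiraghi-type, as in magnesium-mediated ortho-formylation) delivers the chelated aldehyde to C8a, the only free ortho position, closing ring B as a six-membered carbocycle; the C1 carbinol configuration is erased in step 21.

Step 20
Reactants: 29 (5S)-5-[(2S,6S)-7-(TBS-oxy)-6-methylheptan-2-yl]-2-methoxy-5,6,7,8-tetrahydronaphthalene-1,8-diol
Product: 30 tert-butyl (5S)-5-[(2S,6S)-7-(TBS-oxy)-6-methylheptan-2-yl]-8-hydroxy-2-methoxy-5,6,7,8-tetrahydronaphthalen-1-yl carbonate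
Conditions: Boc2O (1.1 equiv), i-Pr2NEt, DMAP (cat.), CH2Cl2, 0 °C
Reagents that add atoms: di-tert-butyl dicarbonate, CC(C)(C)OC(=O)OC(=O)OC(C)(C)C
Why: Base-catalysed O-acylation occurs at the more acidic phenol and gives the established precursor for low-temperature o-quinone methide generation.

Step 21
Reactants: 30 tert-butyl (5S)-5-[(2S,6S)-7-(TBS-oxy)-6-methylheptan-2-yl]-8-hydroxy-2-methoxy-5,6,7,8-tetrahydronaphthalen-1-yl carbonate
Product: 32 (5S,8R)-5-[(2S,6S)-7-(TBS-oxy)-6-methylheptan-2-yl]-2-methoxy-8-methyl-5,6,7,8-tetrahydronaphthalen-1-ol, via o-quinone methide 31 (not isolated)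
Conditions: MeMgBr (4 equiv), Et2O–toluene, −78 °C → rt; NH4Cl work-up
Reagents that add atoms: methylmagnesium bromide, C[Mg]Br
Why: The Grignard reagent deprotonates the C1 alcohol, the Boc group transfers to that oxygen and is expelled to give 31, and MeMgBr adds 1,4 with rearomatisation (o-quinone methide alkylation of O-Boc salicyl alcohols); the methyl group should enter pseudoaxially on the face opposite the pseudoaxial C4 side chain, giving the 1,4-trans (1R) product.

Step 22
Reactants: 32 (5S,8R)-5-[(2S,6S)-7-(TBS-oxy)-6-methylheptan-2-yl]-2-methoxy-8-methyl-5,6,7,8-tetrahydronaphthalen-1-ol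
Product: 33 tert-butyl{[(2S,6S)-6-[(1S,4R)-6-methoxy-5-(methoxymethoxy)-4-methyl-1,2,3,4-tetrahydronaphthalen-1-yl]-2-methylheptyl]oxy}dimethylsilane
Conditions: NaH, MOMCl, THF–DMF, 0 °C → rt
Reagents that add atoms: chloromethyl methyl ether, COCCl
Why: Williamson-type O-alkylation of the sodium phenoxide installs an acid-labile group that tolerates alkyllithiums.

Step 23
Reactants: 33 tert-butyl{[(2S,6S)-6-[(1S,4R)-6-methoxy-5-(methoxymethoxy)-4-methyl-1,2,3,4-tetrahydronaphthalen-1-yl]-2-methylheptyl]oxy}dimethylsilane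
Product: 35 methyl (5R,8S)-8-[(2S,6S)-7-(TBS-oxy)-6-methylheptan-2-yl]-3-methoxy-4-(methoxymethoxy)-5-methyl-5,6,7,8-tetrahydronaphthalene-2-carboxylate, via C6 aryllithium 34 (not isolated)
Conditions: n-BuLi, TMEDA, Et2O, 0 °C; then cannulate into ClCO2Me, −78 °C
Reagents that add atoms: methyl chloroformate, COC(=O)Cl
Why: Directed ortho-metalation: H-6 is the only ring hydrogen ortho to an oxygen substituent (the C7 methoxy group), so lithiation and acylation place the ester at C6.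

Step 24
Reactants: 35 methyl (5R,8S)-8-[(2S,6S)-7-(TBS-oxy)-6-methylheptan-2-yl]-3-methoxy-4-(methoxymethoxy)-5-methyl-5,6,7,8-tetrahydronaphthalene-2-carboxylate
Product: 36 methyl (5R,8S)-4-hydroxy-8-[(2S,6S)-7-hydroxy-6-methylheptan-2-yl]-3-methoxy-5-methyl-5,6,7,8-tetrahydronaphthalene-2-carboxylate (target)
Conditions: HCl (1.25 M in MeOH), rt → 40 °C
Reagents that add atoms: none
Why: Acid-catalysed methanolysis cleaves the MOM acetal and the primary TBS ether in one operation, and methanol as solvent cannot scramble the methyl ester.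

Compound list

1 | furfural | O=Cc1ccco1 | starting material
2 | 5-hydroxyfuran-2(5H)-one (racemic) | O=C1OC(O)C=C1 | intermediate
3 | (1R,2S,5R)-menthol | O[C@@H]1C[C@H](C)CC[C@H]1C(C)C | starting material
4 | (5R)-5-{[(1R,2S,5R)-5-methyl-2-(propan-2-yl)cyclohexyl]oxy}furan-2(5H)-one | O=C1O[C@@H](O[C@@H]2C[C@H](C)CC[C@H]2C(C)C)C=C1 | intermediate
5 | 5-bromo-2-methoxyphenol | COc1ccc(Br)cc1O | starting material
6 | (5-bromo-2-methoxyphenoxy)triisopropylsilane | COc1ccc(Br)cc1O[Si](C(C)C)(C(C)C)C(C)C | intermediate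
7 | {4-methoxy-3-[(triisopropylsilyl)oxy]phenyl}magnesium bromide | COc1ccc([Mg]Br)cc1O[Si](C(C)C)(C(C)C)C(C)C | intermediate
8 | iodomethane | CI | starting material
9 | bromomagnesium bis{4-methoxy-3-[(triisopropylsilyl)oxy]phenyl}cuprate | COc1ccc([Cu-]c2ccc(OC)c(O[Si](C(C)C)(C(C)C)C(C)C)c2)cc1O[Si](C(C)C)(C(C)C)C(C)C.Br[Mg+] | intermediate
10 | bromomagnesium (4S,5R)-4-Ar-5-[(1R,2S,5R)-menthyloxy]-4,5-dihydrofuran-2-olate | Br[Mg]OC1O[C@@H](O[C@@H]2C[C@H](C)CC[C@H]2C(C)C)[C@H](c2ccc(OC)c(O[Si](C(C)C)(C(C)C)C(C)C)c2)C=1 | intermediate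
11 | (3R,4S,5R)-4-{4-methoxy-3-[(triisopropylsilyl)oxy]phenyl}-3-methyl-5-{[(1R,2S,5R)-5-methyl-2-(propan-2-yl)cyclohexyl]oxy}oxolan-2-one | O=C1O[C@@H](O[C@@H]2C[C@H](C)CC[C@H]2C(C)C)[C@H](c2ccc(OC)c(O[Si](C(C)C)(C(C)C)C(C)C)c2)[C@H]1C | intermediate
12 | (2R,3S)-3-(1,3-dithian-2-yl)-3-{4-methoxy-3-[(triisopropylsilyl)oxy]phenyl}-2-methylpropanoic acid | OC(=O)[C@H](C)[C@@H](c1ccc(OC)c(O[Si](C(C)C)(C(C)C)C(C)C)c1)C1SCCCS1 | intermediate
13 | (2R,3S)-3-(1,3-dithian-2-yl)-3-{4-methoxy-3-[(triisopropylsilyl)oxy]phenyl}-2-methylpropan-1-ol | OC[C@H](C)[C@@H](c1ccc(OC)c(O[Si](C(C)C)(C(C)C)C(C)C)c1)C1SCCCS1 | intermediate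
14 | (2R,3S)-3-(1,3-dithian-2-yl)-3-{4-methoxy-3-[(triisopropylsilyl)oxy]phenyl}-2-methylpropanal | O=C[C@H](C)[C@@H](c1ccc(OC)c(O[Si](C(C)C)(C(C)C)C(C)C)c1)C1SCCCS1 | intermediate
15 | 2-[(1S,2S)-4-methoxy-1-{4-methoxy-3-[(triisopropylsilyl)oxy]phenyl}-2-methylbut-3-en-1-yl]-1,3-dithiane (E/Z mixture) | COC=C[C@H](C)[C@@H](c1ccc(OC)c(O[Si](C(C)C)(C(C)C)C(C)C)c1)C1SCCCS1 | intermediate
16 | (3S,4S)-4-(1,3-dithian-2-yl)-4-{4-methoxy-3-[(triisopropylsilyl)oxy]phenyl}-3-methylbutanal | O=CC[C@H](C)[C@@H](c1ccc(OC)c(O[Si](C(C)C)(C(C)C)C(C)C)c1)C1SCCCS1 | intermediate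
17 | (R)-3-bromo-2-methylpropan-1-ol | OC[C@@H](C)CBr | starting material
18 | (R)-2-methyl-3-[(1-phenyl-1H-tetrazol-5-yl)sulfanyl]propan-1-ol | OC[C@@H](C)CSc1nnnn1-c1ccccc1 | intermediate
19 | 5-{[(R)-3-(tert-butyldimethylsilyloxy)-2-methylpropyl]sulfanyl}-1-phenyl-1H-tetrazole | CC(C)(C)[Si](C)(C)OC[C@@H](C)CSc1nnnn1-c1ccccc1 | intermediate
20 | 5-{[(R)-3-(tert-butyldimethylsilyloxy)-2-methylpropyl]sulfonyl}-1-phenyl-1H-tetrazole | CC(C)(C)[Si](C)(C)OC[C@@H](C)CS(=O)(=O)c1nnnn1-c1ccccc1 | intermediate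
21 | potassium salt of 20 deprotonated at the carbon alpha to sulfur | CC(C)(C)[Si](C)(C)OC[C@@H](C)[CH-]S(=O)(=O)c1nnnn1-c1ccccc1.[K+] | intermediate
22 | tert-butyl{[(2S,3E,6S,7S)-7-(1,3-dithian-2-yl)-7-{4-methoxy-3-[(triisopropylsilyl)oxy]phenyl}-2,6-dimethylhept-3-en-1-yl]oxy}dimethylsilane | CC(C)(C)[Si](C)(C)OC[C@@H](C)/C=C/C[C@H](C)[C@@H](c1ccc(OC)c(O[Si](C(C)C)(C(C)C)C(C)C)c1)C1SCCCS1 | intermediate
23 | 2-lithio derivative of 22 (lithium on the dithiane C2, the future C3) | CC(C)(C)[Si](C)(C)OC[C@@H](C)/C=C/C[C@H](C)[C@@H](c1ccc(OC)c(O[Si](C(C)C)(C(C)C)C(C)C)c1)C1([Li])SCCCS1 | intermediate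
24 | 2-{2-[(1S,2S,4E,6S)-7-(tert-butyldimethylsilyloxy)-1-{4-methoxy-3-[(triisopropylsilyl)oxy]phenyl}-2,6-dimethylhept-4-en-1-yl]-1,3-dithian-2-yl}ethan-1-ol | CC(C)(C)[Si](C)(C)OC[C@@H](C)/C=C/C[C@H](C)[C@@H](c1ccc(OC)c(O[Si](C(C)C)(C(C)C)C(C)C)c1)C1(CCO)SCCCS1 | intermediate
25 | (4S,5S,9S)-10-(tert-butyldimethylsilyloxy)-4-{4-methoxy-3-[(triisopropylsilyl)oxy]phenyl}-5,9-dimethyldecan-1-ol | CC(C)(C)[Si](C)(C)OC[C@@H](C)CCC[C@H](C)[C@@H](c1ccc(OC)c(O[Si](C(C)C)(C(C)C)C(C)C)c1)CCCO | intermediate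
26 | (4S,5S,9S)-10-(tert-butyldimethylsilyloxy)-4-{4-methoxy-3-[(triisopropylsilyl)oxy]phenyl}-5,9-dimethyldecanal | CC(C)(C)[Si](C)(C)OC[C@@H](C)CCC[C@H](C)[C@@H](c1ccc(OC)c(O[Si](C(C)C)(C(C)C)C(C)C)c1)CCC=O | intermediate
27 | (4S,5S,9S)-10-(tert-butyldimethylsilyloxy)-4-(3-hydroxy-4-methoxyphenyl)-5,9-dimethyldecanal | CC(C)(C)[Si](C)(C)OC[C@@H](C)CCC[C@H](C)[C@@H](c1ccc(OC)c(O)c1)CCC=O | intermediate
28 | chloromagnesium phenoxide of 27 | CC(C)(C)[Si](C)(C)OC[C@@H](C)CCC[C@H](C)[C@@H](c1ccc(OC)c(O[Mg]Cl)c1)CCC=O | intermediate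
29 | (5S)-5-[(2S,6S)-7-(tert-butyldimethylsilyloxy)-6-methylheptan-2-yl]-2-methoxy-5,6,7,8-tetrahydronaphthalene-1,8-diol (both carbinol epimers) | COc1ccc2c(c1O)C(O)CC[C@H]2[C@@H](C)CCC[C@H](C)CO[Si](C)(C)C(C)(C)C | intermediate
30 | tert-butyl (5S)-5-[(2S,6S)-7-(tert-butyldimethylsilyloxy)-6-methylheptan-2-yl]-8-hydroxy-2-methoxy-5,6,7,8-tetrahydronaphthalen-1-yl carbonate (both carbinol epimers) | COc1ccc2c(c1OC(=O)OC(C)(C)C)C(O)CC[C@H]2[C@@H](C)CCC[C@H](C)CO[Si](C)(C)C(C)(C)C | intermediate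
31 | (5S)-5-[(2S,6S)-7-(tert-butyldimethylsilyloxy)-6-methylheptan-2-yl]-2-methoxy-6,7-dihydronaphthalen-1(5H)-one (o-quinone methide) | COC1=CC=C2C(=CCC[C@H]2[C@@H](C)CCC[C@H](C)CO[Si](C)(C)C(C)(C)C)C1=O | intermediate
32 | (5S,8R)-5-[(2S,6S)-7-(tert-butyldimethylsilyloxy)-6-methylheptan-2-yl]-2-methoxy-8-methyl-5,6,7,8-tetrahydronaphthalen-1-ol | COc1ccc2c(c1O)[C@H](C)CC[C@H]2[C@@H](C)CCC[C@H](C)CO[Si](C)(C)C(C)(C)C | intermediate
33 | tert-butyl{[(2S,6S)-6-[(1S,4R)-6-methoxy-5-(methoxymethoxy)-4-methyl-1,2,3,4-tetrahydronaphthalen-1-yl]-2-methylheptyl]oxy}dimethylsilane | COc1ccc2c(c1OCOC)[C@H](C)CC[C@H]2[C@@H](C)CCC[C@H](C)CO[Si](C)(C)C(C)(C)C | intermediate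
34 | aryllithium from 33, lithium on the ring carbon ortho to the methoxy group (C6) | COc1c([Li])cc2c(c1OCOC)[C@H](C)CC[C@H]2[C@@H](C)CCC[C@H](C)CO[Si](C)(C)C(C)(C)C | intermediate
35 | methyl (5R,8S)-8-[(2S,6S)-7-(tert-butyldimethylsilyloxy)-6-methylheptan-2-yl]-3-methoxy-4-(methoxymethoxy)-5-methyl-5,6,7,8-tetrahydronaphthalene-2-carboxylate | COC(=O)c1cc2c(c(OCOC)c1OC)[C@H](C)CC[C@H]2[C@@H](C)CCC[C@H](C)CO[Si](C)(C)C(C)(C)C | intermediate
36 | methyl (5R,8S)-4-hydroxy-8-[(2S,6S)-7-hydroxy-6-methylheptan-2-yl]-3-methoxy-5-methyl-5,6,7,8-tetrahydronaphthalene-2-carboxylate (1R,4S,11S,15S in the target numbering) | COC(=O)c1cc2c(c(O)c1OC)[C@H](C)CC[C@H]2[C@@H](C)CCC[C@H](C)CO | target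

Total step count: 24. Longest linear sequence: 19 steps (steps 1, 2, 5–10 and 14–24).

Steps most likely to fail

Step 19 (ring B closure). If magnesium chelation is weak, the aldehyde may self-condense or the phenoxide may attack through C5, para to oxygen, instead of through C8a. The fallback replaces the ionic magnesium template by a covalent boron tether that is isolated. It sets out from 27, which is condensed with PhB(OH)2 and catalytic propionic acid in refluxing toluene with removal of water. The aryl boronate delivers the aldehyde to the ortho carbon through a six-membered cyclic transition state and gives the cyclic phenylboronate F1. Exchange with propane-1,3-diol in THF releases diol 29, where the route resumes at step 20.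

Step 21 (methylation at C1). Facial discrimination by the remote C4 side chain may be insufficient, or the o-quinone methide may tautomerise to the styrene before it is captured. The fallback moves C1 control from the substrate to a catalyst and sets out from 29. MnO2 in CH2Cl2 oxidises the benzylic alcohol to the hydroxy tetralone F2. Excess MeMgBr gives the tertiary carbinol F3, and PPTS in warm toluene dehydrates it to the 1-methyl-3,4-dihydronaphthalene F4. Asymmetric hydrogenation with a chiral phosphine–oxazoline iridium catalyst of the type [Ir(cod)(PHOX)]BArF, using the enantiomer that delivers hydrogen to the C1 face syn to the C4 side chain, returns to 32.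

Step 15 (dithiane alkylation). Metalation of the congested 2-substituted dithiane may be incomplete, oxirane opening may be slow, and ring or benzylic lithiation may compete. The fallback abandons the umpolung for a carbonyl olefination and sets out from 22. MeI and CaCO3 in aqueous MeCN unmask the C3 aldehyde F5, which is kept cold and used at once because H-4 is benzylic and alpha to the carbonyl. The non-basic stabilised ylide Ph3P=CHCO2Me in CH2Cl2 at 0 °C gives the dienoate F6. H2 over PtO2 in EtOAc saturates both alkenes to the ester F7. i-Bu2AlH in CH2Cl2 at −78 °C gives aldehyde 26, where the route resumes at step 18.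

Further compounds

F1 | step 19 | (6S)-6-[(2S,6S)-7-(tert-butyldimethylsilyloxy)-6-methylheptan-2-yl]-9-methoxy-2-phenyl-3a,4,5,6-tetrahydronaphtho[1,8-de][1,3,2]dioxaborinine (cyclic phenylboronate of 29) | COc1ccc2c3c1OB(c1ccccc1)OC3CC[C@H]2[C@@H](C)CCC[C@H](C)CO[Si](C)(C)C(C)(C)C
F2 | step 21 | (4S)-4-[(2S,6S)-7-(tert-butyldimethylsilyloxy)-6-methylheptan-2-yl]-8-hydroxy-7-methoxy-3,4-dihydronaphthalen-1(2H)-one | COc1ccc2c(c1O)C(=O)CC[C@H]2[C@@H](C)CCC[C@H](C)CO[Si](C)(C)C(C)(C)C
F3 | step 21 | (4S)-4-[(2S,6S)-7-(tert-butyldimethylsilyloxy)-6-methylheptan-2-yl]-7-methoxy-1-methyl-1,2,3,4-tetrahydronaphthalene-1,8-diol (both C1 epimers) | COc1ccc2c(c1O)C(C)(O)CC[C@H]2[C@@H](C)CCC[C@H](C)CO[Si](C)(C)C(C)(C)C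
F4 | step 21 | (5S)-5-[(2S,6S)-7-(tert-butyldimethylsilyloxy)-6-methylheptan-2-yl]-2-methoxy-8-methyl-5,6-dihydronaphthalen-1-ol | COc1ccc2c(c1O)C(C)=CC[C@H]2[C@@H](C)CCC[C@H](C)CO[Si](C)(C)C(C)(C)C
F5 | step 15 | (2S,3S,5E,7S)-8-(tert-butyldimethylsilyloxy)-2-{4-methoxy-3-[(triisopropylsilyl)oxy]phenyl}-3,7-dimethyloct-5-enal | CC(C)(C)[Si](C)(C)OC[C@@H](C)/C=C/C[C@H](C)[C@@H](c1ccc(OC)c(O[Si](C(C)C)(C(C)C)C(C)C)c1)C=O
F6 | step 15 | methyl (2E,4R,5S,7E,9S)-10-(tert-butyldimethylsilyloxy)-4-{4-methoxy-3-[(triisopropylsilyl)oxy]phenyl}-5,9-dimethyldeca-2,7-dienoate | CC(C)(C)[Si](C)(C)OC[C@@H](C)/C=C/C[C@H](C)[C@@H](c1ccc(OC)c(O[Si](C(C)C)(C(C)C)C(C)C)c1)/C=C/C(=O)OC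
F7 | step 15 | methyl (4S,5S,9S)-10-(tert-butyldimethylsilyloxy)-4-{4-methoxy-3-[(triisopropylsilyl)oxy]phenyl}-5,9-dimethyldecanoate | CC(C)(C)[Si](C)(C)OC[C@@H](C)CCC[C@H](C)[C@@H](c1ccc(OC)c(O[Si](C(C)C)(C(C)C)C(C)C)c1)CCC(=O)OC
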